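The easy step is to turn one setting at a time and see what it does to Z.

| flask | L | E | X | temperature | remark | time |
|---|---|---|---|---|---|---|
| Thursday's | 0.80 M | 1.2 M | 0.80 M | 105 °C | run made earlier |  |
| Wednesday's | 0.80 M | 1.8 M | 0.80 M | 122 °C | run made earlier |  |
| Saturday's | 0.80 M | 2.4 M | 1.6 M | 105 °C | run made earlier |  |
| blue | 0.80 M | 2.40 M | 0.800 M |  | at 135 °C until 40 min, from then on at 110 °C | 2.0 h |
| teal | 0.80 M | 2.40 M | 0.800 M | 110 °C |  | 2.0 h |
| red | 0.80 M | 2.40 M | 0.800 M | 135 °C |  | 2.0 h |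

- Thursday's (time / min: Z / %, L / %): 10.0: 17, 78; 25.0: 28, 66; 50.0: 32, 61; 80.0: 30, 60
- Wednesday's (time / min: Z / %, L / %): 3.00: 32, 69; 6.00: 41, 54; 15.0: 44, 44; 40.0: 37, 40
- Saturday's (time / min: Z / %, L / %): 6.00: 24, 73; 12.0: 37, 60; 30.0: 49, 44; 80.0: 48, 46

(standard deviation of a reading: 1.5 percentage points)



1. the flask with the highest amount of Z, in percent of the L charged ("all alike" if they lie within 1.5 percentage points) (blue / teal / red / all alike)
2. final Z, as a percentage of the L charged, in blue
3. final Z, as a percentage of the L charged, in teal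
4. final Z, as a percentage of the L charged, in red

The amount of E comes first. E is the reagent, so by hand more of it should lift Z, and at 105 °C Saturday's 2.4 M reads 49% of Z at 30.0 min, more than the 32% that Thursday's 1.2 M reads at 50.0 min, though Saturday's also holds twice the X. Blue, teal and red each hold 2.40 M, so this setting does not separate them.

Temperature comes next. Heat should hurry the rise, and Wednesday's, at 122 °C and with 1.8 M of E, reads 44% as early as 15.0 min.

Time comes last: by hand, waiting helps until Z peaks and harms afterwards. Wednesday's Z reads 44% at 15.0 min and 37% at 40.0 min, which gives a rate of 0.00693 min⁻¹. Thursday's falls from 32% to 30% between 50.0 min and 80.0 min, which gives 0.00215 min⁻¹, but that is a drop of 2 percentage points on a scatter of 1.5 points, so it is rough.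

Carrying the same slope in temperature, I get 0.00303 min⁻¹ at 110 °C and 0.0170 min⁻¹ at 135 °C. This is the drain rate, a pseudo-first-order constant for the falling Z pool, and multiplied by time it counts turnovers.

Teal gets 0.364 turnovers and red 2.03. Blue gets 0.921, and its hot 40 min counts for more than its cool remainder. Teal has the fewest. Starting from Saturday's 49% as a rough pool, I commit to 34.0% in teal, 19.5% in blue and 6.41% in red.

The forecast names teal, with 15% in blue, 45% in teal and 3% in red, saying “teal keeps most of its Z”, and its teal stands higher than mine.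

The flasks give 16.0% in blue, 39.3% in teal and 3.88% in red, so teal holds the most.

    L + E ⇌ Z (K = 0.750 M⁻¹, k = 0.0357 M⁻¹ min⁻¹, Ea = 92.0 kJ mol⁻¹, ΔH = 20.0 kJ mol⁻¹)
    L + Z → Q (k = 0.00326 M⁻¹ min⁻¹, Ea = 103 kJ mol⁻¹)
    L ⇌ G (K = 0.884, k = 0.00232 min⁻¹, Ea = 120 kJ mol⁻¹, ΔH = −24.0 kJ mol⁻¹)
    X + E ⇌ D (K = 0.0928 M⁻¹, k = 0.00311 M⁻¹ min⁻¹, Ea = 78.0 kJ mol⁻¹, ΔH = −37.0 kJ mol⁻¹)
    E → J (k = 0.00350 min⁻¹, Ea = 116 kJ mol⁻¹)
    (constants at 110 °C)

In teal, the half-life of my drain rate is 3.81 h, far longer than the 0.25 h of L by the forward step to Z alone at 2.00 h, and teal's Z falls from 47.8% at 1.00 h to 39.3% at 2.00 h, a rate of 0.00329 min⁻¹ against my 0.00303 min⁻¹. Read on to 8.00 h, my drain rate takes teal's 39.3% down to 13.2%, and that flask holds 12.9%.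

The earlier runs and the new flask were computed from invented constants; noise was put on by code.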